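## Structural features

Ugonin G is kaempferol carrying a C10 terpenoid group on ring A. The flavonol core is ring A (C4a, C5–C8, C8a; hydroxyls on C5 and C7), the 4-pyranone ring C (O1, C2, C3–OH, C4=O) and the 4-hydroxyphenyl ring B on C2. C6, the carbon between the phenolic carbons C5 and C7, bears the methylene C7', which is bonded to C1' of a 2,6,6-trimethylcyclohex-2-ene (ring D, C1'–C6'). C1' is the only stereocenter (R); it is a C–H centre wedged between the quaternary C6' and the trisubstituted C2'=C3' bond, with no neighbouring stereocenter or heteroatom to relay control. The fragile parts are that double bond and the oxidant- and base-sensitive 3-hydroxy-4-pyranone: the alkene can move to C1'=C2' and erase the stereocenter, or be protonated so that the C2' cation is captured by O5 or O7 as a pyran. The real difficulty is the C6–C7'–C1' link: C7' is neopentyl-like, C6 is flanked on both sides, and the bond has to be made while the C1' configuration and the position of the ring D alkene are fixed. The key step exploits that C7' is benzylic and C1' is allylic to C2'=C3': with a carboxyl on C7', the array C3'=C2'–C1'–C7'–CO2H is the product pattern of a [3,3] shift of an ester on C3', so bond, configuration and alkene position all derive from one carbinol centre. A second feature used is the mirror symmetry of a 2-substituted phloroglucinol (C6 on the axis, the future O1 para to it), which makes the two carbons that can become C4a equivalent and so decides C6 against C8.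

## Logic of the disconnections

23 ⇒ 21. Cut: the three O–CH2 acetal bonds on O5, O7 and O4'. Reason: the phenols must be masked through the base, radical and photochemical steps. Gain: one protecting group type throughout, which also directs the metalation that builds ring A. Demand: the cleavage must run without a free strong acid, otherwise C2'=C3' is protonated and O5 or O7 closes a pyran.

21 ⇒ 18 + 19. Cut: O1–C2 and C2–C3 of ring C, and the C3–OH bond. Reason: ring C then comes from an aldol condensation and an oxidative closure, both in alkaline medium where ring D is inert. Gain: ring B and C2 come from 19, and 18 has a single free phenol ortho to the acyl group, so O1 is predetermined and the terpenoid can only end on C6. Demand: six-membered closure must beat the five-membered mode.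

18 ⇒ 17 ⇒ 15. Cut: the C4–C4a bond, then the O-acetyl bond. Reason: in 17 the carbon para to the ester oxygen carries C7' and the two ortho carbons are mirror images, so an O-to-C acyl shift can give only 18. Gain: C4 and C3 arrive as an acetyl group on the oxygen that becomes O1, without an acidic acylation. Demand: neutral conditions, and one oxygen of 15 that can be freed selectively (the silyl ether).

15 ⇒ 13. Cut: a carboxyl group is put back on C7'. Reason: it is a traceless activating group that turns the C1'–C7' bond into a sigmatropic retron. Gain: the aryl-bearing carbon becomes an enolisable ester α-carbon. Demand: a reductive decarboxylation through the benzylic C7' radical that leaves C1' and C2'=C3' untouched.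

13 ⇒ 10 (key). Cut: C1'–C7'; reconnect O to C3'. Reason: this is the hindered bond of the target, and the [3,3] shift makes it intramolecularly at the more hindered allyl terminus, transfers chirality from C3' to C1' and places the alkene at C2'=C3' by mechanism. Gain: 13, with its quaternary-flanked stereocenter, reduces to an ester of an achiral acid and a simple secondary allylic alcohol. Demand: the shift must outrun ionisation of the allylic ester despite compression against the C6' methyl groups. In one sentence: an Ireland–Claisen rearrangement of 10 makes the C1'–C7' bond and the stereocenter together.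

10 ⇒ 9 + 2. Cut: the ester C(O)–O bond. Reason: convergence of the ring A fragment with the chiral fragment. Gain: two fragments of comparable size. Demand: acylation with retention at the carbinol carbon.

9 ⇒ 7 ⇒ 5. Cut: the C6–C7' bond and the bond from C7' to the future carboxyl carbon (a two-carbon unit from an epoxide), then the oxidation level. Reason: the carbon between the two acetal oxygens of 5 is the most acidic ring position. Gain: the mirror-symmetric ring A with its side chain comes from a symmetric triether in two steps. Demand: metalation only between the acetal oxygens, which the bulky silyl ether secures.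

5 ⇒ 4 ⇒ 3. Cut: the Si–O bond and two O–CH2 bonds. Reason: the oxygen para to C6 (future O1) must differ from the other two (future O5, O7). Gain: the whole C6/C8 question is settled here, on a symmetric triol. Demand: a statistical double protection with separation.

2 ⇒ 1. Cut: the carbinol C–H bond. Reason: a catalytic enantioselective ketone reduction is the simplest source of the one stereocenter. Gain: an achiral purchasable enone. Demand: high facial selectivity, since the enantiomeric purity of 23 is fixed here.

## Other disconnections considered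

Alternative 1: Cut C6–C7' as aryl anion plus aldehyde; this is the union most chemists would draw first. The aryllithium 6 would add to (R)-α-cyclocitral A1 to give carbinol A2, followed by benzylic deoxygenation and the same ring C construction. Grounds against it:
- A1 has its stereocenter α to the formyl group and allylic to C2'=C3', so a basic nucleophile can enolise it, which racemises C1' or moves the alkene into conjugation.
- A1 needs an asymmetric synthesis of its own.
- The addition is bimolecular between a di-ortho-substituted aryllithium and a carbonyl next to two fully substituted carbons, where deprotonation competes.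
- Deoxygenation of A2 passes through a reactive centre at C7' next to C1'.

The chosen plan makes the same bond intramolecularly and creates C1' in the same event, never α to a carbonyl.

Alternative 2: Cut C1'–C6' (ring D). The forward step is a cation–olefin cyclisation of the 6-geranyl flavonol ether A3 with a chiral acid, ended by loss of the C3' proton. Grounds against it:
- Termination is not regiocontrolled: proton loss from C3', from the C2' methyl or towards C1'=C2' gives three alkene isomers.
- O5 and O7, or their acetals, can capture the C2' cation; this is the path to the pyran-fused congeners.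
- Enantiofacial control over a terminal trisubstituted alkene far from any binding group is expected to be weak.

It is one step, but with three open selectivities, where the sigmatropic plan has none of these.

Alternative 3: Cut the C1'–H bond, a stereoconvergent protonation. Aryl ketone A4 (C7' as carbonyl), used as the racemate, would be deprotonated to the planar lithium dienolate A5; a chiral proton donor would return (R)-A4, and the carbonyl would then be reduced to CH2. It is attractive because both enantiomers funnel into one. Grounds against it: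
- C1' stays enolisable until the carbonyl is gone.
- Removal of a carbonyl flanked by two ortho oxygens and a neopentyl-like carbon needs reduction plus a separate deoxygenation, under conditions that threaten C1' or the alkene.
- Protonation of A5 at C3' (the conjugated isomer) competes, and the chiral proton source is stoichiometric.

Step count and risk both exceed those of the chosen plan.

Key step: step 7

Remark: ketone 1, triol 3 and aldehyde 19 are taken as purchasable, and operations run in one flask without isolation are counted as one step.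

## Route

Step 1
Reactants: 1 2,4,4-trimethylcyclohex-2-en-1-one
Product: 2 (1S)-2,4,4-trimethylcyclohex-2-en-1-ol
Conditions: (R)-Me-CBS oxazaborolidine (10 mol%), BH3·SMe2, THF, −20 °C; then MeOH
Reagents that add atoms: none
Why: Corey–Bakshi–Shibata reduction with (R)-2-methyl-CBS-oxazaborolidine; the alkenyl branch C2(Me)=C3 acts as the large group, so hydride should be delivered to the face that gives the (S)-carbinol. This centre becomes C3' and is the only source of chirality in the route.

Step 2
Reactants: 3 phloroglucinol
Product: 4 3,5-bis(methoxymethoxy)phenol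
Conditions: MOMCl (2 equiv), i-Pr2NEt, CH2Cl2/DMF, 0 °C → rt
Reagents that add atoms: chloromethyl methyl ether, COCCl
Why: O-alkylation of the phenol with the chloromethyl ether; the reaction is statistical, so the bis-ether is separated from mono- and tris-ether, which can be recycled. The remaining hydroxyl is the oxygen that becomes O1.

Step 3
Reactants: 4 3,5-bis(methoxymethoxy)phenol
Product: 5 1,3-bis(methoxymethoxy)-5-(triisopropylsilyloxy)benzene
Conditions: i-Pr3SiCl, imidazole, DMF, rt
Reagents that add atoms: chlorotriisopropylsilane, CC(C)[Si](Cl)(C(C)C)C(C)C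
Why: Silylation of the remaining phenol; the bulky, non-directing silyl ether shields its two ortho positions so that step 4 metalates only between the acetal oxygens, and it can later be removed by fluoride without acid.

Step 4
Reactants: 5 1,3-bis(methoxymethoxy)-5-(triisopropylsilyloxy)benzene
Product: 7 2-[2,6-bis(methoxymethoxy)-4-(triisopropylsilyloxy)phenyl]ethanol, via aryllithium 6 (not isolated)
Conditions: n-BuLi, THF, 0 °C; then ethylene oxide (excess), 0 °C → rt; then H2O
Reagents that add atoms: ethylene oxide, C1CO1
Why: Directed ortho-metalation at the doubly chelated, most acidic C–H between the two methoxymethoxy groups, then SN2 opening of the epoxide by the aryllithium. This installs C7' and the carbon that becomes the carboxyl group, and the ring keeps its mirror symmetry.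

Step 5
Reactants: 7 2-[2,6-bis(methoxymethoxy)-4-(triisopropylsilyloxy)phenyl]ethanol
Product: 9 [2,6-bis(methoxymethoxy)-4-(triisopropylsilyloxy)phenyl]acetic acid, via arylacetaldehyde 8 (not isolated)
Conditions: TEMPO (20 mol%), PhI(OAc)2 (2.2 equiv), MeCN/H2O, rt
Reagents that add atoms: water, O
Why: Oxoammonium (TEMPO = 2,2,6,6-tetramethylpiperidin-1-oxyl) oxidation of the primary alcohol to the aldehyde, whose hydrate is oxidised on to the acid in the aqueous medium. Acetic acid is the only acid present, so acetals and silyl ether should survive.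

Step 6
Reactants: 9 [2,6-bis(methoxymethoxy)-4-(triisopropylsilyloxy)phenyl]acetic acid; 2 (1S)-2,4,4-trimethylcyclohex-2-en-1-ol
Product: 10 (1S)-2,4,4-trimethylcyclohex-2-en-1-yl [2,6-bis(methoxymethoxy)-4-(triisopropylsilyloxy)phenyl]acetate
Conditions: DCC, DMAP (10 mol%), CH2Cl2, 0 °C → rt
Reagents that add atoms: none
Why: Steglich esterification (DMAP = 4-(dimethylamino)pyridine); the carbinol C–O bond is not broken, so the (S) configuration is retained in the allylic ester.

Step 7
Reactants: 10 (1S)-2,4,4-trimethylcyclohex-2-en-1-yl [2,6-bis(methoxymethoxy)-4-(triisopropylsilyloxy)phenyl]acetate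
Product: 13 (2RS)-2-[2,6-bis(methoxymethoxy)-4-(triisopropylsilyloxy)phenyl]-2-[(1R)-2,6,6-trimethylcyclohex-2-en-1-yl]acetic acid, via silyl ketene acetal 11 (not isolated), via trimethylsilyl ester 12 (not isolated)
Conditions: LiN(SiMe3)2, THF, −78 °C; Me3SiCl/Et3N, −78 °C → rt; toluene, 80 °C; then H2O, pH 5
Reagents that add atoms: none
Why: Ireland–Claisen rearrangement: LiN(SiMe3)2 removes a benzylic α-proton of 10 (acidified by ester and aryl ring) and the enolate is O-silylated to ketene acetal 11. On warming, 11 undergoes a concerted [3,3] sigmatropic shift through a six-membered cyclic array that breaks the C3'–O bond and forms C1'–C7' while the ring alkene moves to C2'=C3'; the closest known reaction type is the ester enolate Claisen rearrangement of cyclohex-2-enyl arylacetates. No ring is closed: ring D is already present and the six-membered array exists only in the transition state. The new stereocenter C1' is controlled by the carbinol centre of 10, because the allyl unit lies in a ring and the ketene acetal carbon can reach C1' only on the face from which the oxygen leaves (suprafacial 1,3-transfer), which converts (S) at the carbinol into (R) at C1'. The second new centre, C7', is not controlled and need not be, since step 8 removes it, so chair or boat geometry and ketene acetal geometry are irrelevant. The selectivities needed are O- over C-silylation, [3,3] shift over ionisation of the allylic ester, and bond formation at the hindered terminus C1' next to C6'; the internal silyl quench, the apolar medium and above all the intramolecular delivery secure them, whereas a bimolecular or π-allyl process would choose the unhindered terminus. The alkene position is fixed by the mechanism and not by a proton loss, so no double-bond isomer can arise. Work-up at pH 5 cleaves silyl ester 12 without touching the acetals or inducing lactonisation onto C2'.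

Step 8
Reactants: 13 (2RS)-2-[2,6-bis(methoxymethoxy)-4-(triisopropylsilyloxy)phenyl]-2-[(1R)-2,6,6-trimethylcyclohex-2-en-1-yl]acetic acid
Product: 15 1,3-bis(methoxymethoxy)-5-(triisopropylsilyloxy)-2-{[(1R)-2,6,6-trimethylcyclohex-2-en-1-yl]methyl}benzene, via thiohydroxamate ester 14 (not isolated)
Conditions: N-hydroxypyridine-2-thione, DCC, DMAP (cat.), CH2Cl2, rt, dark; then t-BuSH (excess), hν (visible), rt
Reagents that add atoms: none
Why: Barton reductive decarboxylation: the O-acyl thiohydroxamate fragments under light to CO2 and the benzylic C7' radical, which abstracts hydrogen from the thiol in a chain. C1' is not involved, the alkene is inert to the chain carriers, and the uncontrolled C7' centre disappears.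

Step 9
Reactants: 15 1,3-bis(methoxymethoxy)-5-(triisopropylsilyloxy)-2-{[(1R)-2,6,6-trimethylcyclohex-2-en-1-yl]methyl}benzene
Product: 17 3,5-bis(methoxymethoxy)-4-{[(1R)-2,6,6-trimethylcyclohex-2-en-1-yl]methyl}phenyl acetate, via tetrabutylammonium phenoxide 16 (not isolated)
Conditions: Bu4NF, THF, 0 °C; then Ac2O, 0 °C → rt
Reagents that add atoms: acetic anhydride, CC(=O)OC(C)=O
Why: Fluoride cleaves the Si–O bond and the ammonium phenoxide is acetylated in the same flask; acetals and the ring D alkene are inert to both reagents.

Step 10
Reactants: 17 3,5-bis(methoxymethoxy)-4-{[(1R)-2,6,6-trimethylcyclohex-2-en-1-yl]methyl}phenyl acetate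
Product: 18 1-[6-hydroxy-2,4-bis(methoxymethoxy)-3-{[(1R)-2,6,6-trimethylcyclohex-2-en-1-yl]methyl}phenyl]ethanone
Conditions: hν (254 nm), MeCN (degassed), rt
Reagents that add atoms: none
Why: Photo-Fries rearrangement: homolysis of the ester C(O)–O bond and recombination of the caged acyl/phenoxyl pair at an ortho carbon. The para carbon is blocked by C7' and the two ortho carbons are equivalent by symmetry, so a single hydroxy ketone should form, with its free hydroxyl on the future O1, and no acid is involved.

Step 11
Reactants: 18 1-[6-hydroxy-2,4-bis(methoxymethoxy)-3-{[(1R)-2,6,6-trimethylcyclohex-2-en-1-yl]methyl}phenyl]ethanone; 19 4-(methoxymethoxy)benzaldehyde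
Product: 21 3-hydroxy-5,7-bis(methoxymethoxy)-2-[4-(methoxymethoxy)phenyl]-6-{[(1R)-2,6,6-trimethylcyclohex-2-en-1-yl]methyl}-4H-chromen-4-one, via chalcone 20 (not isolated)
Conditions: KOH, EtOH/H2O, rt; then 30% H2O2, 0 °C → rt
Reagents that add atoms: hydrogen peroxide, OO
Why: Claisen–Schmidt condensation followed by Algar–Flynn–Oyamada oxidation: hydroperoxide epoxidises the enone, the single free ortho phenoxide opens the epoxide at the benzylic carbon in the six-membered mode, and further oxidation gives the 3-hydroxy-4-pyranone. Alkaline peroxide does not attack the isolated C2'=C3' bond, and because only the future O1 is free the terpenoid ends up on C6.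

Step 12
Reactants: 21 3-hydroxy-5,7-bis(methoxymethoxy)-2-[4-(methoxymethoxy)phenyl]-6-{[(1R)-2,6,6-trimethylcyclohex-2-en-1-yl]methyl}-4H-chromen-4-one
Product: 23 Ugonin G, via tetrakis(trimethylsilyl) ether 22 (not isolated)
Conditions: Me3SiOTf, 2,2'-bipyridyl, CH2Cl2, 0 °C → rt; then H2O
Reagents that add atoms: none
Why: The silyl triflate–bipyridyl pair converts aryl methoxymethyl ethers into aryl silyl ethers by way of N-(methoxymethyl)pyridinium salts in a medium that never holds a free strong acid, and water then hydrolyses the silyl ethers. This avoids protonation of C2'=C3' and capture of the C2' cation by O5 or O7, and C1' is untouched.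

## Compound list

1 | 2,4,4-trimethylcyclohex-2-en-1-one | O=C1CCC(C)(C)C=C1C | starting material
2 | (1S)-2,4,4-trimethylcyclohex-2-en-1-ol | O[C@H]1CCC(C)(C)C=C1C | intermediate
3 | phloroglucinol (benzene-1,3,5-triol) | Oc1cc(O)cc(O)c1 | starting material
4 | 3,5-bis(methoxymethoxy)phenol | COCOc1cc(O)cc(OCOC)c1 | intermediate
5 | 1,3-bis(methoxymethoxy)-5-(triisopropylsilyloxy)benzene | COCOc1cc(OCOC)cc(O[Si](C(C)C)(C(C)C)C(C)C)c1 | intermediate
6 | [2,6-bis(methoxymethoxy)-4-(triisopropylsilyloxy)phenyl]lithium | [Li]c1c(OCOC)cc(O[Si](C(C)C)(C(C)C)C(C)C)cc1OCOC | intermediate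
7 | 2-[2,6-bis(methoxymethoxy)-4-(triisopropylsilyloxy)phenyl]ethanol | OCCc1c(OCOC)cc(O[Si](C(C)C)(C(C)C)C(C)C)cc1OCOC | intermediate
8 | [2,6-bis(methoxymethoxy)-4-(triisopropylsilyloxy)phenyl]acetaldehyde | O=CCc1c(OCOC)cc(O[Si](C(C)C)(C(C)C)C(C)C)cc1OCOC | intermediate
9 | [2,6-bis(methoxymethoxy)-4-(triisopropylsilyloxy)phenyl]acetic acid | OC(=O)Cc1c(OCOC)cc(O[Si](C(C)C)(C(C)C)C(C)C)cc1OCOC | intermediate
10 | (1S)-2,4,4-trimethylcyclohex-2-en-1-yl [2,6-bis(methoxymethoxy)-4-(triisopropylsilyloxy)phenyl]acetate | O=C(Cc1c(OCOC)cc(O[Si](C(C)C)(C(C)C)C(C)C)cc1OCOC)O[C@H]1CCC(C)(C)C=C1C | intermediate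
11 | trimethylsilyl ketene acetal of 10 (double-bond geometry open) | C[Si](C)(C)OC(=Cc1c(OCOC)cc(O[Si](C(C)C)(C(C)C)C(C)C)cc1OCOC)O[C@H]1CCC(C)(C)C=C1C | intermediate
12 | trimethylsilyl ester of 13 (both C7' epimers) | CC1=CCCC(C)(C)[C@H]1C(C(=O)O[Si](C)(C)C)c1c(OCOC)cc(O[Si](C(C)C)(C(C)C)C(C)C)cc1OCOC | intermediate
13 | (2RS)-2-[2,6-bis(methoxymethoxy)-4-(triisopropylsilyloxy)phenyl]-2-[(1R)-2,6,6-trimethylcyclohex-2-en-1-yl]acetic acid | CC1=CCCC(C)(C)[C@H]1C(C(=O)O)c1c(OCOC)cc(O[Si](C(C)C)(C(C)C)C(C)C)cc1OCOC | intermediate
14 | 2-thioxopyridin-1(2H)-yl ester of 13 (thiohydroxamate ester, both C7' epimers) | CC1=CCCC(C)(C)[C@H]1C(C(=O)On1ccccc1=S)c1c(OCOC)cc(O[Si](C(C)C)(C(C)C)C(C)C)cc1OCOC | intermediate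
15 | 1,3-bis(methoxymethoxy)-5-(triisopropylsilyloxy)-2-{[(1R)-2,6,6-trimethylcyclohex-2-en-1-yl]methyl}benzene | CC1=CCCC(C)(C)[C@H]1Cc1c(OCOC)cc(O[Si](C(C)C)(C(C)C)C(C)C)cc1OCOC | intermediate
16 | tetrabutylammonium 3,5-bis(methoxymethoxy)-4-{[(1R)-2,6,6-trimethylcyclohex-2-en-1-yl]methyl}phenoxide | CC1=CCCC(C)(C)[C@H]1Cc1c(OCOC)cc([O-])cc1OCOC.CCCC[N+](CCCC)(CCCC)CCCC | intermediate
17 | 3,5-bis(methoxymethoxy)-4-{[(1R)-2,6,6-trimethylcyclohex-2-en-1-yl]methyl}phenyl acetate | CC1=CCCC(C)(C)[C@H]1Cc1c(OCOC)cc(OC(C)=O)cc1OCOC | intermediate
18 | 1-[6-hydroxy-2,4-bis(methoxymethoxy)-3-{[(1R)-2,6,6-trimethylcyclohex-2-en-1-yl]methyl}phenyl]ethanone | CC1=CCCC(C)(C)[C@H]1Cc1c(OCOC)cc(O)c(C(C)=O)c1OCOC | intermediate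
19 | 4-(methoxymethoxy)benzaldehyde | COCOc1ccc(C=O)cc1 | starting material
20 | (2E)-1-[6-hydroxy-2,4-bis(methoxymethoxy)-3-{[(1R)-2,6,6-trimethylcyclohex-2-en-1-yl]methyl}phenyl]-3-[4-(methoxymethoxy)phenyl]prop-2-en-1-one | CC1=CCCC(C)(C)[C@H]1Cc1c(OCOC)cc(O)c(C(=O)/C=C/c2ccc(OCOC)cc2)c1OCOC | intermediate
21 | 3-hydroxy-5,7-bis(methoxymethoxy)-2-[4-(methoxymethoxy)phenyl]-6-{[(1R)-2,6,6-trimethylcyclohex-2-en-1-yl]methyl}-4H-chromen-4-one | CC1=CCCC(C)(C)[C@H]1Cc1c(OCOC)cc2oc(-c3ccc(OCOC)cc3)c(O)c(=O)c2c1OCOC | intermediate
22 | 3,5,7,4'-tetrakis(trimethylsilyl) ether of 23 | CC1=CCCC(C)(C)[C@H]1Cc1c(O[Si](C)(C)C)cc2oc(-c3ccc(O[Si](C)(C)C)cc3)c(O[Si](C)(C)C)c(=O)c2c1O[Si](C)(C)C | intermediate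
23 | Ugonin G | CC1=CCCC(C)(C)[C@H]1Cc1c(O)cc2oc(-c3ccc(O)cc3)c(O)c(=O)c2c1O | target

## Step count and least certain steps

Total: 12 steps. Longest linear sequence: 11 steps (steps 2–12, from 3); step 1 supplies 2 for step 6.

Step 7 (key step). The most likely failure is that compression between the incoming aryl-bearing carbon and the C6' methyl groups slows the [3,3] shift, so that ionisation of the allylic C–O bond, elimination to a diene or C-silylation of the enolate take over. The fallback sets out from 2 and 6 and returns at 15. An orthoester (Johnson–Claisen) rearrangement of 2 with MeC(OEt)3 and catalytic EtCO2H at 140 °C uses a far smaller ketene acetal and should give ethyl [(1R)-2,6,6-trimethylcyclohex-2-en-1-yl]acetate F1 with the same chirality transfer. LiOH would give [(1R)-2,6,6-trimethylcyclohex-2-en-1-yl]acetic acid F2, and N-hydroxyphthalimide with diisopropylcarbodiimide its 1,3-dioxoisoindolin-2-yl ester F3. Aryllithium 6 would be transmetalated with ZnCl2 to [2,6-bis(methoxymethoxy)-4-(triisopropylsilyloxy)phenyl]zinc chloride F4. A decarboxylative Negishi-type coupling of F3 with F4 (NiCl2·dme, 4,4'-di-tert-butyl-2,2'-bipyridine, THF/DMF, rt) would then form the C6–C7' bond and deliver 15, bypassing steps 5 to 8.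

Step 8. The most likely failures are incomplete acylation of the thiohydroxamic acid by the very hindered acid and, after fragmentation, capture of the stabilised C7' radical by the thiocarbonyl group instead of hydrogen transfer from the thiol. The fallback sets out from 13 and returns at 15, with no new compound. It is a direct photocatalytic hydrodecarboxylation of the free acid (9-mesityl-10-methylacridinium tetrafluoroborate and PhSSPh as catalysts, i-Pr2NEt, CF3CH2OH, 450 nm), in which the carboxylate is oxidised by electron transfer and no acyl derivative has to be made.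

Step 10. The most likely failures are escape of the acyl/phenoxyl pair from the solvent cage, which returns the phenol, and photocycloaddition of the excited arene to the C2'=C3' bond across the short tether. The fallback sets out from 17 and returns at 18. Methanolysis (K2CO3, MeOH) would give 3,5-bis(methoxymethoxy)-4-{[(1R)-2,6,6-trimethylcyclohex-2-en-1-yl]methyl}phenol F5. Magnesium-mediated ortho-formylation (MgCl2, Et3N, paraformaldehyde, MeCN, reflux) at one of the two equivalent ortho carbons would give 6-hydroxy-2,4-bis(methoxymethoxy)-3-{[(1R)-2,6,6-trimethylcyclohex-2-en-1-yl]methyl}benzaldehyde F6. MeMgBr would give 1-[6-hydroxy-2,4-bis(methoxymethoxy)-3-{[(1R)-2,6,6-trimethylcyclohex-2-en-1-yl]methyl}phenyl]ethanol F7, and MnO2 would oxidise this benzylic alcohol to 18.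

Step 11. The most likely failure is closure of the epoxide intermediate in the five-membered mode to an aurone, favoured when the ketone is twisted out of the ring plane by the ortho acetal oxygen; retro-aldol loss of the chalcone is a lesser risk. The fallback sets out from 18 and returns at 21 by a Baker–Venkataraman sequence:
- 4-(Methoxymethoxy)benzoyl chloride in pyridine would give 2-acetyl-3,5-bis(methoxymethoxy)-4-{[(1R)-2,6,6-trimethylcyclohex-2-en-1-yl]methyl}phenyl 4-(methoxymethoxy)benzoate F8.
- KOH in pyridine would rearrange it to 1-[6-hydroxy-2,4-bis(methoxymethoxy)-3-{[(1R)-2,6,6-trimethylcyclohex-2-en-1-yl]methyl}phenyl]-3-[4-(methoxymethoxy)phenyl]propane-1,3-dione F9.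
- Buffered cyclodehydration (NaOAc, AcOH, 100 °C) would give 5,7-bis(methoxymethoxy)-2-[4-(methoxymethoxy)phenyl]-6-{[(1R)-2,6,6-trimethylcyclohex-2-en-1-yl]methyl}-4H-chromen-4-one F10.
- Lithiation at C3 (LiN(i-Pr)2, THF, −78 °C), borylation with B(OMe)3 and oxidation with H2O2/AcOH would install the 3-hydroxyl and give 21.

## Further compounds

F1 | step 7 | ethyl [(1R)-2,6,6-trimethylcyclohex-2-en-1-yl]acetate | CC1=CCCC(C)(C)[C@H]1CC(=O)OCC
F2 | step 7 | [(1R)-2,6,6-trimethylcyclohex-2-en-1-yl]acetic acid | CC1=CCCC(C)(C)[C@H]1CC(=O)O
F3 | step 7 | 1,3-dioxoisoindolin-2-yl [(1R)-2,6,6-trimethylcyclohex-2-en-1-yl]acetate | CC1=CCCC(C)(C)[C@H]1CC(=O)ON1C(=O)c2ccccc2C1=O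
F4 | step 7 | [2,6-bis(methoxymethoxy)-4-(triisopropylsilyloxy)phenyl]zinc chloride | Cl[Zn]c1c(OCOC)cc(O[Si](C(C)C)(C(C)C)C(C)C)cc1OCOC
F0 | step 8 | none | none
F5 | step 10 | 3,5-bis(methoxymethoxy)-4-{[(1R)-2,6,6-trimethylcyclohex-2-en-1-yl]methyl}phenol | CC1=CCCC(C)(C)[C@H]1Cc1c(OCOC)cc(O)cc1OCOC
F6 | step 10 | 6-hydroxy-2,4-bis(methoxymethoxy)-3-{[(1R)-2,6,6-trimethylcyclohex-2-en-1-yl]methyl}benzaldehyde | CC1=CCCC(C)(C)[C@H]1Cc1c(OCOC)cc(O)c(C=O)c1OCOC
F7 | step 10 | 1-[6-hydroxy-2,4-bis(methoxymethoxy)-3-{[(1R)-2,6,6-trimethylcyclohex-2-en-1-yl]methyl}phenyl]ethanol (both carbinol epimers) | CC1=CCCC(C)(C)[C@H]1Cc1c(OCOC)cc(O)c(C(C)O)c1OCOC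
F8 | step 11 | 2-acetyl-3,5-bis(methoxymethoxy)-4-{[(1R)-2,6,6-trimethylcyclohex-2-en-1-yl]methyl}phenyl 4-(methoxymethoxy)benzoate | CC1=CCCC(C)(C)[C@H]1Cc1c(OCOC)cc(OC(=O)c2ccc(OCOC)cc2)c(C(C)=O)c1OCOC
F9 | step 11 | 1-[6-hydroxy-2,4-bis(methoxymethoxy)-3-{[(1R)-2,6,6-trimethylcyclohex-2-en-1-yl]methyl}phenyl]-3-[4-(methoxymethoxy)phenyl]propane-1,3-dione | CC1=CCCC(C)(C)[C@H]1Cc1c(OCOC)cc(O)c(C(=O)CC(=O)c2ccc(OCOC)cc2)c1OCOC
F10 | step 11 | 5,7-bis(methoxymethoxy)-2-[4-(methoxymethoxy)phenyl]-6-{[(1R)-2,6,6-trimethylcyclohex-2-en-1-yl]methyl}-4H-chromen-4-one | CC1=CCCC(C)(C)[C@H]1Cc1c(OCOC)cc2oc(-c3ccc(OCOC)cc3)cc(=O)c2c1OCOC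
A1 | alternative 1 | (1R)-2,6,6-trimethylcyclohex-2-ene-1-carbaldehyde, (R)-α-cyclocitral | CC1=CCCC(C)(C)[C@H]1C=O
A2 | alternative 1 | [2,6-bis(methoxymethoxy)-4-(triisopropylsilyloxy)phenyl][(1R)-2,6,6-trimethylcyclohex-2-en-1-yl]methanol (both carbinol epimers) | CC1=CCCC(C)(C)[C@H]1C(O)c1c(OCOC)cc(O[Si](C(C)C)(C(C)C)C(C)C)cc1OCOC
A3 | alternative 2 | 6-[(2E)-3,7-dimethylocta-2,6-dien-1-yl]-3-hydroxy-5,7-bis(methoxymethoxy)-2-[4-(methoxymethoxy)phenyl]-4H-chromen-4-one | CC(C)=CCC/C(C)=C/Cc1c(OCOC)cc2oc(-c3ccc(OCOC)cc3)c(O)c(=O)c2c1OCOC
A4 | alternative 3 | [2,6-bis(methoxymethoxy)-4-(triisopropylsilyloxy)phenyl][(1R)-2,6,6-trimethylcyclohex-2-en-1-yl]methanone | CC1=CCCC(C)(C)[C@H]1C(=O)c1c(OCOC)cc(O[Si](C(C)C)(C(C)C)C(C)C)cc1OCOC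
A5 | alternative 3 | lithium dienolate of A4 | [Li+].[O-]C(=C1C(C)=CCCC1(C)C)c1c(OCOC)cc(O[Si](C(C)C)(C(C)C)C(C)C)cc1OCOC
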